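**Target.** CNP0182751.1 is numbered 12 below. The numbering used in all sections is: 1 2',4',6'-trihydroxyacetophenone; 2 its 4,6-dibenzyl ether; 3 enaminone; 4 5,7-bis(benzyloxy)chromone; 5 phenylboronic acid; 6 (2S)-5,7-bis(benzyloxy)flavanone; 7 hexanoic anhydride; 8 lithium enolate of 6; 9 enol hexanoate; 10 acyloxy epoxide; 11 dibenzyl ether of the target; 12 target.

## The problem

Target 12 has a phloroglucinol-derived ring A (free OH at C5 and C7) fused to the dihydropyranone ring C (O1, C2, C3, C4=O, C4a, C8a), an unsubstituted phenyl ring B on C2 and a hexanoate on O3. The only stereocentres are C2 and C3, adjacent and trans. C3 is α to the C4 ketone and can be equilibrated toward the trans-diequatorial arrangement, so C2 can control C3, but nothing in the molecule controls C2, which must be set by a reagent. Both centres are fragile under base: a C3 enolate expels the O1 phenoxide (retro-oxa-Michael), which opens ring C and erases C2. Halogenation or cation formation at C3 leads to dehydrogenation to the flavone level or to a 2,3-phenyl shift, and the α-acyloxy ketone will not survive hydroxide or alkoxide, so the end game must be neutral. The hexanoyl group must sit on the secondary O3 while two phenols stay free, and in the free triol the C7 phenol is the most reactive hydroxyl, so late acylation is not selective.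

The feature that makes the key step possible is threefold:
- C3 is the only sp3 carbon α to C4 (the other α-position is the aromatic C4a), so only one enol ester can form.
- O3–C3–C4=O is exactly the pattern produced when an enol ester is epoxidised and its acyl group moves from O4 to the new oxygen on C3.
- C4 is bonded to ring A, whose O1, O5 and O7 are ortho/para to C4a and stabilise positive charge at C4, and the C2 phenyl blocks one face of C3=C4.

## Retrosynthesis

**12 ⇒ 11.** The two phenolic O–H bonds are traced back to O–CH2Ph bonds. Benzyl ethers are chosen over silyl, acetal or acyl protection because they leave by neutral hydrogenolysis; fluoride, acid or base would threaten the α-acyloxy ketone and ring C. The forward step must spare the cyclic benzylic C2–O1 bond.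

**11 ⇒ 9 (through 10).** The C3–O3 bond is cut and the hexanoyl group is moved back from O3 to O4, giving enol ester 9. The neighbouring cuts are worse: hydroxylation then acylation costs two steps and exposes a base-labile α-ketol, and direct acyloxylation with electrophilic halogen or hypervalent-iodine reagents puts cationic character on C3. Precursor 9 has one stereocentre and one oxygen fewer, and its acyl group sits on the only oxygen available at that stage. The forward reaction must epoxidise C3=C4 anti to the C2 phenyl (epoxide 10) and collapse 10 with retention at C3.

**9 ⇒ 6 + 7.** The O4–acyl bond is cut to give flavanone 6 and hexanoic anhydride 7, joined through lithium enolate 8. Regiochemistry is not an issue because C3 is the only enolisable position. The forward reaction needs O- rather than C-acylation, and trapping of 8 faster than loss of the O1 phenoxide.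

**6 ⇒ 4 + 5.** The C2–C1' bond is cut to give chromone 4 and phenylboronic acid 5. This is preferred over the O1–C2 cut (chalcone cyclisation), which is reversible and erodes configuration at C2, whereas the C–C bond is formed irreversibly. Chromone 4 is flat, achiral and lacks ring B. The forward reaction must be an enantioselective conjugate phenylation that tolerates an electron-rich enone.

**4 ⇒ 2 ⇒ 1.** O1–C2 and C2–C3 are cut: the chromone C2 carbon is a one-carbon unit condensed onto the acetyl group of 2 (enaminone 3) and closed by the ortho phenol. Acetophenone 2 comes from 1 by double benzylation; the hydroxyl hydrogen-bonded to the carbonyl stays free and later becomes O1.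

## Roads not taken

**Alternative 1:** the chalcone epoxide route, cutting O1–C2 with the C3 oxygen held as an oxirane. Chalcone A1 (all three phenols as MOM ethers) would be epoxidised enantioselectively (Julia–Colonna conditions) to A2. Acid would then remove the MOM groups, and the freed 2'-phenol would open the oxirane at the benzylic carbon (6-endo, inversion) to give pinobanksin A3.
- The benzylic carbon carries an unsubstituted phenyl, so opening needs acid strong enough to allow partial ionisation, which costs inversion fidelity and invites 5-exo closure at the other oxirane carbon.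
- The product A3 is the free triol, whose C7 phenol out-competes O3, so a protect–acylate–deprotect cycle follows.
- The count rises to eight or nine steps, against six here, and the chosen plan never has a free hydroxyl competing for the acyl group.

**Alternative 2:** the C2–C1' cut made with the ester already at C3. Enantioselective conjugate phenylation of 3-(hexanoyloxy)chromone A4 would be followed by thermodynamic protonation at C3.
- The α-oxygenated, trisubstituted enone of A4 should insert into an aryl–metal bond much more slowly than the unsubstituted chromone.
- Its enol-type ester is easily cleaved by the aqueous base that such additions use.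
- A4 needs its own C3 oxidation of the chromone first.
- The chosen plan uses the same C–C bond formation on chromone 4, where the reaction type is established.

**Alternative 3:** a dynamic, chalcone-isomerase-like closure, cutting O1–C2 of 11. An asymmetric oxa-Michael cyclisation of α-(hexanoyloxy)-2'-hydroxychalcone A5 with a bifunctional base catalyst would funnel both alkene isomers and both C3 epimers into trans-11.
- The cyclisation is reversible under the conditions that promote it, so configuration at C2 is open to erosion.
- Unactivated 2'-hydroxychalcones cyclise with weak enantiocontrol.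
- The free phenol can take the acyl group from the enol ester (O to O transfer).
- A5, an enol ester of a 1,2-diketone, is not easy to make cleanly.
- The chosen plan fixes C2 by an irreversible C–C bond formation instead.

Key step: step 5

Remark on the chemistry: the sense of induction in step 3 is assigned by analogy with Rh/(S)-BINAP additions to 2-cyclohexenone (same enone face, which for 4 is the C2 Re face); if the chromone responded in the opposite sense, the (R)-ligand would be used and nothing else would change.

## Route

Step 1
Reactants: 1 2',4',6'-trihydroxyacetophenone
Product: 2 1-[2,4-bis(benzyloxy)-6-hydroxyphenyl]ethan-1-one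
Conditions: BnBr (2.1 equiv), K2CO3 (2.2 equiv), DMF, 20 °C
Reagents that add atoms: benzyl bromide, BrCc1ccccc1
Why: Williamson ether synthesis; the para hydroxyl and one of the two equivalent ortho hydroxyls are alkylated, and the remaining ortho hydroxyl, hydrogen-bonded to the acetyl carbonyl, should stay free, so only one dibenzyl ether is expected.

Step 2
Reactants: 2 1-[2,4-bis(benzyloxy)-6-hydroxyphenyl]ethan-1-one
Product: 4 chromone 5,7-bis(benzyloxy)-4H-chromen-4-one, via enaminone 3 (not isolated)
Conditions: Me2NCH(OMe)2 (3 equiv), toluene, 100 °C; then conc. HCl, CH2Cl2, 40 °C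
Reagents that add atoms: N,N-dimethylformamide dimethyl acetal, COC(OC)N(C)C
Why: Condensation of the acetyl CH3 with the formamide acetal gives enaminone 3; acid then promotes 6-endo addition of the phenol oxygen to the β-carbon and loss of dimethylamine, the standard chromone synthesis; no stereocentre is formed.

Step 3
Reactants: 4 5,7-bis(benzyloxy)-4H-chromen-4-one; 5 phenylboronic acid (2 equiv)
Product: 6 (2S)-5,7-bis(benzyloxy)-2-phenylchroman-4-one
Conditions: [RhCl(C2H4)2]2 (2.5 mol %), (S)-MeO-F12-BIPHEP (5.5 mol %), KOH (10 mol %), toluene/H2O 10:1, 25 °C
Reagents that add atoms: phenylboronic acid 5, OB(O)c1ccccc1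
Why: Rh-catalysed asymmetric 1,4-addition of an arylboronic acid (Hayashi–Miyaura reaction), a reaction type established for chromones; the aryl–Rh species inserts C2=C3 with phenyl delivered to the C2 Re face under control of the (S)-biaryl bisphosphine, and water protonates the Rh enolate, setting C2 as S. Low base loading and ambient temperature should keep retro-oxa-Michael opening of 6 suppressed.

Step 4
Reactants: 6 (2S)-5,7-bis(benzyloxy)-2-phenylchroman-4-one; 7 hexanoic anhydride (2 equiv)
Product: 9 enol ester (2S)-5,7-bis(benzyloxy)-2-phenyl-2H-chromen-4-yl hexanoate, via lithium enolate 8 (not isolated)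
Conditions: LiHMDS (1.1 equiv), THF, −78 °C, 15 min; then cannulated into 7, THF, −78 → −40 °C
Reagents that add atoms: hexanoic anhydride 7, CCCCCC(=O)OC(=O)CCCCC; lithium hexamethyldisilazide, [Li+].C[Si](C)(C)[N-][Si](C)(C)C (lithium in 8 only)
Why: Kinetic deprotonation at C3, the only enolisable position, and O-acylation of the lithium enolate by inverse addition to excess anhydride (enol ester formation from a metal enolate). At −78 °C expulsion of the O1 phenoxide from 8 should be slow relative to trapping, so C2 stays S.

Step 5
Reactants: 9 (2S)-5,7-bis(benzyloxy)-2-phenyl-2H-chromen-4-yl hexanoate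
Product: 11 (2R,3R)-5,7-bis(benzyloxy)-4-oxo-2-phenylchroman-3-yl hexanoate, via acyloxy epoxide 10 (not isolated)
Conditions: DMDO (1.3 equiv, acetone), CH2Cl2, −20 → 0 °C; evaporate; anhydrous p-TsOH (10 mol %), CH2Cl2, 0 → 20 °C
Reagents that add atoms: dimethyldioxirane, CC1(C)OO1
Why: Dimethyldioxirane should transfer oxygen to the electron-rich C3=C4 enol ester bond of 9 through the usual concerted spiro transition state, from the face opposite the C2 phenyl group, to give acyloxy epoxide 10. Acid should then break the oxirane C4–O bond and not C3–O, because C4 carries the acyloxy oxygen and ring A, whose O1, O5 and O7 lie ortho/para to C4a and stabilise the cation. The freed O3 adds to the ester carbonyl to give a cyclic ortho-acid bridging O3 and O4, which collapses to the C4 ketone and the O3 ester, a net 1,2-acyl transposition with retention at C3. The closest known reaction type is the epoxidation of enol esters followed by acid-catalysed rearrangement of the α-acyloxy epoxides to α-acyloxy ketones, the ester counterpart of the Rubottom oxidation. No ring of the product is closed; the two transient rings are the oxirane (concerted oxygen transfer) and the 1,3-dioxolane ortho-acid (5-exo-trig). The new stereocentre C3 (R) is controlled by the existing C2 centre, which is not touched and changes its descriptor from S to R only because C3 now outranks phenyl. The step needs anti facial selectivity and the retentive pathway: the C2 phenyl shields one face, ring A secures ionisation at C4, and any cis ester formed by a concerted invertive shift should drain to the trans-diequatorial 11 by acid-catalysed enolisation at C3. Chemoselectivity for the enol double bond over ring A and the benzylic CH2 groups rests on low temperature and a small excess of oxidant.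

Step 6
Reactants: 11 (2R,3R)-5,7-bis(benzyloxy)-4-oxo-2-phenylchroman-3-yl hexanoate
Product: 12 (2R,3R)-5,7-dihydroxy-4-oxo-2-phenylchroman-3-yl hexanoate
Conditions: H2 (1 atm), 10 % Pd/C, EtOAc, 20 °C
Reagents that add atoms: none
Why: Hydrogenolysis of the two aryl benzyl ethers under neutral conditions; the primary O-benzyl groups should cleave much faster than the cyclic secondary benzylic C2–O1 bond, and with no acid or base present the α-acyloxy ketone and both stereocentres should be untouched.

## Compound list

1 | 1-(2,4,6-trihydroxyphenyl)ethan-1-one (2',4',6'-trihydroxyacetophenone) | CC(=O)c1c(O)cc(O)cc1O | starting material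
2 | 1-[2,4-bis(benzyloxy)-6-hydroxyphenyl]ethan-1-one | CC(=O)c1c(O)cc(OCc2ccccc2)cc1OCc1ccccc1 | intermediate
3 | (E)-1-[2,4-bis(benzyloxy)-6-hydroxyphenyl]-3-(dimethylamino)prop-2-en-1-one | CN(C)/C=C/C(=O)c1c(O)cc(OCc2ccccc2)cc1OCc1ccccc1 | intermediate (not isolated)
4 | 5,7-bis(benzyloxy)-4H-chromen-4-one | O=c1ccoc2cc(OCc3ccccc3)cc(OCc3ccccc3)c12 | intermediate
5 | phenylboronic acid | OB(O)c1ccccc1 | starting material
6 | (2S)-5,7-bis(benzyloxy)-2-phenylchroman-4-one | O=C1C[C@@H](c2ccccc2)Oc2cc(OCc3ccccc3)cc(OCc3ccccc3)c21 | intermediate
7 | hexanoic anhydride | CCCCCC(=O)OC(=O)CCCCC | starting material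
8 | lithium (2S)-5,7-bis(benzyloxy)-2-phenyl-2H-chromen-4-olate | [Li+].[O-]C1=C[C@@H](c2ccccc2)Oc2cc(OCc3ccccc3)cc(OCc3ccccc3)c21 | intermediate (not isolated)
9 | (2S)-5,7-bis(benzyloxy)-2-phenyl-2H-chromen-4-yl hexanoate | CCCCCC(=O)OC1=C[C@@H](c2ccccc2)Oc2cc(OCc3ccccc3)cc(OCc3ccccc3)c21 | intermediate
10 | (2R,3R,4R)-5,7-bis(benzyloxy)-3,4-epoxy-2-phenylchroman-4-yl hexanoate (oxirane oxygen anti to the 2-phenyl group) | CCCCCC(=O)O[C@@]12O[C@@H]1[C@@H](c1ccccc1)Oc1cc(OCc3ccccc3)cc(OCc3ccccc3)c12 | intermediate (not isolated)
11 | (2R,3R)-5,7-bis(benzyloxy)-4-oxo-2-phenylchroman-3-yl hexanoate | CCCCCC(=O)O[C@H]1C(=O)c2c(OCc3ccccc3)cc(OCc3ccccc3)cc2O[C@@H]1c1ccccc1 | intermediate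
12 | (2R,3R)-5,7-dihydroxy-4-oxo-2-phenylchroman-3-yl hexanoate | CCCCCC(=O)O[C@H]1C(=O)c2c(O)cc(O)cc2O[C@@H]1c1ccccc1 | target

## Step count and risks

Total steps: 6. Longest linear sequence: 6 (from 1).

**Step 5 (key step).**
- Most likely failure: the acyloxy epoxide collapses the wrong way. This could be a concerted shift with inversion at C3 that is not then corrected by enolisation, or capture of the C4 cation by adventitious water with loss of the acyl group.
- Second concern: competing oxidation of the electron-rich ring A.
- Fallback: set out from 6 and oxygenate the lithium enolate directly with 2-(phenylsulfonyl)-3-phenyloxaziridine at −78 °C, anti to the phenyl group. This should give the α-ketol (2R,3R)-5,7-bis(benzyloxy)-3-hydroxy-2-phenylchroman-4-one F1, whose only free hydroxyl is then esterified with hexanoyl chloride and pyridine. The fallback returns to the route at 11.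

**Step 4.**
- Most likely failure: β-elimination of the O1 phenoxide from the enolate before it is trapped, which opens ring C and loses C2; acylation at carbon instead of oxygen is the second risk.
- Fallback: set out from 4 and run the Rh/(S)-BINAP-catalysed conjugate addition with phenylzinc chloride in the presence of chlorotrimethylsilane. The rhodium enolate is silylated as it forms, giving the silyl enol ether {[(2S)-5,7-bis(benzyloxy)-2-phenyl-2H-chromen-4-yl]oxy}trimethylsilane F2 without a free enolate. Fluoride-catalysed O-acylation of F2 with hexanoyl fluoride, in which the enolate exists only in catalytic amounts, returns to the route at 9.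

**Step 3.**
- Most likely failure: slow insertion into the electron-rich, vinylogous-ester enone, base-induced ring opening with partial racemisation of the product, or an unexpected sense of induction. The sense can be checked by chiroptical comparison after debenzylation of a sample.
- Fallback: set out from 2. Claisen–Schmidt condensation with benzaldehyde should give the chalcone (E)-1-[2,4-bis(benzyloxy)-6-hydroxyphenyl]-3-phenylprop-2-en-1-one F3, and oxa-Michael cyclisation (NaOAc, EtOH, reflux) the racemic flavanone rac-5,7-bis(benzyloxy)-2-phenylchroman-4-one F4.
- F4 is then resolved kinetically by Noyori asymmetric transfer hydrogenation (Ru/(R,R)-TsDPEN, HCO2H/Et3N). The (R)-ketone should be reduced to the cis alcohol (2R,4R)-5,7-bis(benzyloxy)-2-phenylchroman-4-ol F5, which is separated, leaving the (S)-ketone. The fallback returns at 6 with at most half of the material.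

**Step 6.**
- Most likely failure: over-reduction by hydrogenolysis of the benzylic C2–O1 bond, or slow cleavage of the hindered 5-O-benzyl group leading to long exposure.
- Fallback: set out from 11 and debenzylate without hydrogen, using BCl3 and pentamethylbenzene in CH2Cl2 at −78 °C, which goes directly to 12 and makes no new intermediate.

## Further compounds

F1 | step 5 | (2R,3R)-5,7-bis(benzyloxy)-3-hydroxy-2-phenylchroman-4-one | O[C@H]1C(=O)c2c(OCc3ccccc3)cc(OCc3ccccc3)cc2O[C@@H]1c1ccccc1
F2 | step 4 | {[(2S)-5,7-bis(benzyloxy)-2-phenyl-2H-chromen-4-yl]oxy}trimethylsilane | C[Si](C)(C)OC1=C[C@@H](c2ccccc2)Oc2cc(OCc3ccccc3)cc(OCc3ccccc3)c21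
F3 | step 3 | (E)-1-[2,4-bis(benzyloxy)-6-hydroxyphenyl]-3-phenylprop-2-en-1-one | O=C(/C=C/c1ccccc1)c1c(O)cc(OCc2ccccc2)cc1OCc1ccccc1
F4 | step 3 | rac-5,7-bis(benzyloxy)-2-phenylchroman-4-one | O=C1CC(c2ccccc2)Oc2cc(OCc3ccccc3)cc(OCc3ccccc3)c21
F5 | step 3 | (2R,4R)-5,7-bis(benzyloxy)-2-phenylchroman-4-ol | O[C@@H]1C[C@H](c2ccccc2)Oc2cc(OCc3ccccc3)cc(OCc3ccccc3)c21
F0 | step 6 | none | none
A1 | alternative 1 | (E)-3-phenyl-1-[2,4,6-tris(methoxymethoxy)phenyl]prop-2-en-1-one | COCOc1cc(OCOC)c(C(=O)/C=C/c2ccccc2)c(OCOC)c1
A2 | alternative 1 | [(2R,3S)-3-phenyloxiran-2-yl][2,4,6-tris(methoxymethoxy)phenyl]methanone | O=C(c1c(OCOC)cc(OCOC)cc1OCOC)[C@@H]1O[C@H]1c1ccccc1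
A3 | alternative 1 | (2R,3R)-3,5,7-trihydroxy-2-phenylchroman-4-one (pinobanksin) | O[C@H]1C(=O)c2c(O)cc(O)cc2O[C@@H]1c1ccccc1
A4 | alternative 2 | 5,7-bis(benzyloxy)-4-oxo-4H-chromen-3-yl hexanoate | CCCCCC(=O)Oc1coc2cc(OCc3ccccc3)cc(OCc3ccccc3)c2c1=O
A5 | alternative 3 | (Z)-3-[2,4-bis(benzyloxy)-6-hydroxyphenyl]-3-oxo-1-phenylprop-1-en-2-yl hexanoate | CCCCCC(=O)O/C(=C\c1ccccc1)C(=O)c1c(O)cc(OCc2ccccc2)cc1OCc1ccccc1
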